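The earlier runs and the new flask were computed with made-up constants; the scatter is artificial.

Late in a run, product plus solid substrate should give back the charge, and they come near it: at the last readings the sum is 98.8% in the cedar run and 103% in the birch run. Early the sum falls short: at 0.625 d the birch run gives 76.9%. I take the rest to be dissolved and unread, so I judge progress by product and not by the solid. My decision is whether the next flask can keep 2 mol% of catalyst and 15 d, or needs more.

the same everywhere: solid substrate 1.5 M; gas phase 150 mM (held)

| run | catalyst | remark | time |
|---|---|---|---|
| cedar | 1.3 mol% | run made earlier |  |
| birch | 3 mol% | run made earlier |  |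
| flask | 2 mol% |  | 15 d |

| run | time / d | product / % | solid substrate / % |
|---|---|---|---|
| cedar | 1.67 | 96.0 | 0 |
| cedar | 3.00 | 99.4 | 0.1 |
| cedar | 5.00 | 101.8 | 1.1 |
| cedar | 6.00 | 101.4 | 0.7 |
| cedar | 8.00 | 101.1 | 1.0 |
| cedar | 10.0 | 98.3 | 0.5 |
| birch | 0.625 | 74.6 | 2.3 |
| birch | 1.67 | 99.9 | 1.1 |
| birch | 3.00 | 98.9 | 0 |
| birch | 5.00 | 100.2 | 1.3 |
| birch | 6.00 | 100.6 | 0 |
| birch | 10.0 | 102.8 | 0 |

(readings scatter by 1 percentage point)

* at 15 d, what has stopped the reaction, if anything has (for what has run out or reacted, a solid counts together with what of it has only dissolved) (no working catalyst is left / all of the solid substrate has reacted / it is still moving)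
* how much product there is at 15 d, in percent of the solid substrate charged

- as a solid, counted per litre of solution: solid substrate
- at the start none of the gas phase is in solution
- at the start none of the solid substrate is in solution
- what has only dissolved of solid substrate counts as not reacted
- the reaction counts as stopped when no species that holds the solid substrate changes by six tenths of a point or more over the second half of the time

With the other charges held as in these runs, I assume that catalyst works at a steady pace, so that I can reckon with loading multiplied by time. The reserve of a flask, its loading times its time over the cedar run's loading times the time of its first reading, where product read 96.0%, comes to 13.8 for this flask. The birch run's first reading has a reserve of 0.864 and shows less product, 74.6%, which fits. Its last reading has the same loading times time as this flask, and product there reads 102.8%, with no sign of loss. So I change nothing in the recipe, and I expect product at the charge with the solid substrate gone.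

The forecast names all of the solid substrate has reacted and 100%, from 98.5% to 101.5%: “Even the lower loading has enough catalyst to finish”. The flask gives all of the solid substrate has reacted, with 100% product.

    gas phase ⇌ dissolved gas, rate k1*(csat - [dissolved gas]) (kL = 2.98 × 10⁻⁴ s⁻¹)
    solid substrate ⇌ starting material, rate k2*(cs2 - [starting material]) while solid is left; crystals form when [starting material] > cs2 (solubility = 0.750 M, k = 1.34 × 10⁻⁴ s⁻¹)
    starting material + dissolved gas + catalyst → catalyst + product (k = 0.0123 M⁻² s⁻¹)

This flask holds 98.8% product at 1.50 d, a reserve of 1.38. At 15.0 d the solid substrate, the limiting reagent, stands at 0% and the catalyst at 100%. The neighbour flask, charged with 1.2 mol% of catalyst and left the same time, has a reserve of 8.29, lower than this flask's. It gives 100% product, and 0% of its solid substrate remains, solid or dissolved.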